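All runs are calculated on assumed constants; scatter was added.

**Top reading.** Open dimer read 15.1% at 8.00 min in the dusk run, the very flask asked about, and I had to place its top between the readings.

in all of them: substrate 11 mM
- dusk: the very flask that is asked about, followed so far
- flask: time 1.5 h

dusk run (percent of the substrate charged)

| time / min | open dimer / % | ring / % | substrate / % |
|---|---|---|---|
| 1.50 | 8.9 | 14.8 | 75.7 |
| 4.00 | 14.3 | 33.1 | 52.4 |
| 8.00 | 15.1 | 49.8 | 34.7 |
| 20.0 | 9.2 | 71.9 | 19.6 |
| 50.0 | 2.7 | 84.7 | 12.7 |

(scatter of a reading: 0.3 percentage points)

- time up to 1.5 h at which open dimer stands highest
- the amount of open dimer, in percent of the substrate charged, at that time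

**Two versions.** I drew two versions at the board, both with two substrate making one open dimer. In the first, that step runs one way and dimer climbs without falling, but the dusk readings fall. In the second, the step stays balanced and dimer share equals a constant times substrate share squared. The real flask starts beneath that balanced curve, meets it at the top, where dimer's gain equals its loss, and lies above it afterwards.

**My reckoning.** The ratio read 0.521 at 4.00 min and 1.25 at 8.00 min. I judged that the top lay between them and took the midpoint, 0.887, as the balance number: dimer share over substrate share squared at the top. With dimer near 15.1%, I reckoned substrate at 41.2%, which a straight line between the substrate readings places at 6.52 min.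

**The forecast.** It gave 0.1 h and 15.7%, from “A smooth curve through the 4 and 8 min points”; its time is earlier than mine.

**The result.** The simulation put the top at 0.106 h with 15.7% and substrate 40.3%, a balance number of 0.967.

    substrate ⇌ ring (K = 7.00, k = 0.00196 s⁻¹)
    2 substrate ⇌ open dimer (K = 43.9 L mol⁻¹, k = 0.0634 L mol⁻¹ s⁻¹)

The ring path used substrate 1.4 times as fast as the dimer path at the start and 3.4 times as fast at 0.102 h, forward rates each, so this selectivity factor grew as substrate fell. Scaled with the charge to the neighbour flask of 44 mM, my number gives 5.14% dimer at its 12.0% substrate, and that flask held 5.90% at 1.50 h.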